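**Late slowness.** Slow making late in a run lets the readings bound the share of left-handed product without any mechanism.

| setting | Monday's | Sunday's | Wednesday's | zeta | gamma | theta |
|---|---|---|---|---|---|---|
| left-handed substrate | 0.047 M | 0.047 M | 0.047 M | 0.047 M | 0.047 M | 0.047 M |
| right-handed substrate | 0.047 M | 0.047 M | 0.047 M | 0.047 M | 0.047 M | 0.047 M |
| reagent | 1.8 equiv | 2.6 equiv | 4.7 equiv | 2.00 equiv | 2.50 equiv | 4.00 equiv |
| remark | run made earlier | run made earlier | run made earlier |  |  |  |
| time |  |  |  | 40 h | 40 h | 40 h |

| run | time / h | left-handed product / % | right-handed product / % |
|---|---|---|---|
| Monday's | 3.00 | 14.9 | 11.4 |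
| Monday's | 8.00 | 18.4 | 18.2 |
| Monday's | 15.0 | 20.8 | 20.0 |
| Monday's | 40.0 | 22.2 | 22.8 |
| Sunday's | 5.00 | 19.7 | 18.5 |
| Sunday's | 15.0 | 24.5 | 24.0 |
| Sunday's | 25.0 | 25.7 | 24.8 |
| Sunday's | 40.0 | 25.8 | 26.4 |
| Wednesday's | 5.00 | 26.3 | 23.7 |
| Wednesday's | 15.0 | 30.8 | 30.6 |
| Wednesday's | 25.0 | 30.6 | 30.8 |
| Wednesday's | 40.0 | 32.7 | 31.6 |

(readings scatter by 0.5 percentage points)

- share of left-handed product in all that became left-handed product or right-handed product for zeta, gamma, theta, in this order
- the course of these numbers from the first flask to the last (falls all the way / hardly changes / falls, then rises / rises, then falls / rises all the way)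

- reagent is single-handed; left-handed substrate and right-handed substrate are mirror images of each other, charged as a racemate, each of them at the stated concentration
- the analysis behind the earlier runs scatters by 0.5 percentage points, standard deviation
- "hardly changes" means that all values lie within two and a half points (for a concentration: within two and a half percent of the largest)
- the handed part of reagent does not stay in what it makes, so the products of the two hands are mirror images too

**Memory half-life.** The excess, left-handed minus right-handed product, stands at 3.5 percentage points after 3.00 h in Monday's run and at 0.8 points after 15.0 h. The time in which this excess halves, the memory half-life, reads 5.64 h. It is only a reading, since each product carries a scatter of 0.5 points. The products are mirror images, so the early excess is kinetic control, and equal amounts are thermodynamic control.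

**The bracket.** Monday's first share, 56.7%, gives a crude ceiling, and its mirror, 43.3%, a crude floor.

Replacing the late curve by its mean tightens both. Monday's total gains 4.2 points between 15.0 h and 40.0 h. Were that gain wholly of one hand, the excess would balance at the mean slope times the memory half-life over ln(2). The share would then lie 1.5 points from 50%, so between 48.5% and 51.5%. Wednesday's run gives a narrower 0.73 points.

The curve is flattening, so the mean overstates the making at the end, an error on the safe side. At the memory half-life as read, an excess standing at 15.0 h in Monday's run is reckoned to shrink to 4.63% of itself by 40.0 h. The loadings of zeta and theta lie between these runs, so this reckoning commits to the midpoint, with a flat course.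

**The forecast.** It gives 50%, 50% and 50%, course hardly changes, holding that “the final ratio must be 50:50 whatever the reagent loading”, which stands inside the bracket.

**The flasks.** The simulation gives 50.0%, 50.0% and 50.0%, course hardly changes.

    reagent + left-handed substrate → left-handed product (k = 3.00 M⁻¹ h⁻¹)
    2 reagent → self-condensation product (k = 2.80 M⁻¹ h⁻¹)
    left-handed substrate ⇌ right-handed substrate (k = 1.50 h⁻¹)
    reagent + right-handed substrate → right-handed product (k = 1.60 M⁻¹ h⁻¹)
    reagent → decomposition product (k = 1.10 × 10⁻⁴ h⁻¹)
    left-handed product ⇌ right-handed product (k = 0.320 h⁻¹)

The relaxation half-life of the two products by their interchange alone, 1.08 h in zeta, is short against 40 h. Zeta's products gain 1.3 points from 20.0 h to 40.0 h, and with the memory half-life as read from Monday's run, 5.64 h, a different quantity from that relaxation half-life, the reckoned bracket for zeta stands 0.59 points from the midpoint. In theta, reagent falls under 2% of its charge at 16.1 h, and the 23.9 h that remain, counted in that same reading from Monday's run, make 4.24 memory half-lives.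

The numbers in the tables are simulated for an exercise; scatter was added.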